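**Retrosynthetic overview**
- The (E)-stilbene C=C is cut last: Horner–Wadsworth–Emmons union of a benzodioxanylmethyl phosphonate with 3,5-disilyloxybenzaldehyde, then one global desilylation.
- Both stereocentres (cis, 2S,3R) come from one enantioselective ionic transfer hydrogenation of an achiral 2,3-diaryl-1,4-benzodioxine.
- The six-membered O1–C2–C3–O4–C4a–C8a ring is not closed as such: it grows from the five-membered 1,3-benzodioxole ring of a catechol ketal by a carbene 1,2-oxygen shift, in which the exocyclic carbene carbon enters the ring.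
- Enabling feature: the ketal carbon C2 of the benzodioxole carries both ring oxygens (O1, O3) directly beside the exocyclic carbene carbon. An ester para and a temporary bromine ortho to O1 leave O3 as the migrating oxygen, and the aryl group on C2 (3,5-disilyloxyphenyl) is a poor migrating group.
- Ring order: the three benzene rings are bought (piceatannol, a bromocatechol ester, 3,5-dihydroxybenzaldehyde); benzodioxole ring in step 5, enlarged to the dioxine ring in step 7, saturated in step 8.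

Key step: step 7

Assumption: methyl 3-bromo-4,5-dihydroxybenzoate is taken as a purchasable catechol.

Step 1
Reactants: 1 piceatannol
Product: 2 (E)-1-[3,4-bis(TBSO)phenyl]-2-[3,5-bis(TBSO)phenyl]ethene (TBSO = tert-butyldimethylsilyloxy)
Conditions: TBSCl, imidazole, DMF, rt
Reagents that add atoms: tert-butyldimethylsilyl chloride, CC(C)(C)[Si](C)(C)Cl
Why: Imidazole-promoted silylation of the four phenols (silyl ether formation) masks them for the whole route and creates no stereocentre.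

Step 2
Reactants: 2 (E)-1-[3,4-bis(TBSO)phenyl]-2-[3,5-bis(TBSO)phenyl]ethene
Product: 3 rac-(1R,2R)-1-[3,4-bis(TBSO)phenyl]-2-[3,5-bis(TBSO)phenyl]ethane-1,2-diol (racemic threo diol)
Conditions: OsO4 (cat.), N-methylmorpholine N-oxide, acetone/H2O, rt
Reagents that add atoms: N-methylmorpholine N-oxide, C[N+]1([O-])CCOCC1; water, O
Why: Upjohn syn-dihydroxylation of the electron-rich E-alkene should give the racemic threo diol, whose two stereocentres are erased again in step 3.

Step 3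
Reactants: 3 rac-(1R,2R)-1-[3,4-bis(TBSO)phenyl]-2-[3,5-bis(TBSO)phenyl]ethane-1,2-diol
Product: 4 1-[3,4-bis(TBSO)phenyl]-2-[3,5-bis(TBSO)phenyl]ethane-1,2-dione
Conditions: (COCl)2, DMSO, CH2Cl2, −78 °C; then Et3N
Reagents that add atoms: none
Why: Swern oxidation of both carbinols should give the 1,2-diketone without the C–C cleavage that periodate-type oxidants cause with hydrobenzoins.

Step 4
Reactants: 4 1-[3,4-bis(TBSO)phenyl]-2-[3,5-bis(TBSO)phenyl]ethane-1,2-dione
Product: 5 1-[3,4-bis(TBSO)phenyl]-2-[3,5-bis(TBSO)phenyl]-2,2-dimethoxyethan-1-one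
Conditions: HC(OMe)3, MeOH, TsOH·H2O (cat.), 50 °C
Reagents that add atoms: trimethyl orthoformate, COC(OC)OC
Why: Acid-catalysed ketalisation with orthoformate as water scavenger should stop at the monoketal and occur at the more electrophilic carbonyl, the one whose aryl ring has no para oxygen donor.

Step 5
Reactants: 5 1-[3,4-bis(TBSO)phenyl]-2-[3,5-bis(TBSO)phenyl]-2,2-dimethoxyethan-1-one; 6 methyl 3-bromo-4,5-dihydroxybenzoate
Product: 7 methyl 7-bromo-2-[3,4-bis(TBSO)benzoyl]-2-[3,5-bis(TBSO)phenyl]-1,3-benzodioxole-5-carboxylate (racemic)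
Conditions: TsOH·H2O (cat.), toluene, 100 °C, 5 Å molecular sieves (removal of MeOH)
Reagents that add atoms: none
Why: Acid-catalysed transketalisation, the usual way from dimethyl ketals to catechol ketals, is driven by removal of methanol and five-membered ring formation; the new ketal stereocentre forms as the racemate and is destroyed in step 7.

Step 6
Reactants: 7 methyl 7-bromo-2-[3,4-bis(TBSO)benzoyl]-2-[3,5-bis(TBSO)phenyl]-1,3-benzodioxole-5-carboxylate
Product: 8 N-tosylhydrazone of ketone 7 (racemic)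
Conditions: TsNHNH2, PPTS (cat.), THF/MeOH, 60 °C
Reagents that add atoms: p-toluenesulfonyl hydrazide, Cc1ccc(cc1)S(=O)(=O)NN
Why: Tosylhydrazone formation at the only remaining ketone places the carbene precursor on the carbon that bears the 3,4-disilyloxyphenyl ring.

Step 7
Reactants: 8 N-tosylhydrazone of ketone 7
Product: 10 methyl 8-bromo-3-[3,4-bis(TBSO)phenyl]-2-[3,5-bis(TBSO)phenyl]-1,4-benzodioxine-6-carboxylate, via diazo ketal 9 (not isolated)
Conditions: NaH, THF, 0 °C; then Rh2(OAc)4 (2 mol%), BnEt3NCl (10 mol%), 1,4-dioxane, 70 °C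
Reagents that add atoms: none
Why: Proposed new method: NaH and heat turn 8 into diazo ketal 9 (Bamford–Stevens), Rh2(OAc)4 converts it into an electrophilic rhodium carbene directly beside the ketal carbon C2, a lone pair of ring oxygen O3 adds to the carbene carbon to give a bicyclic three-membered oxonium ylide, and cleavage of the C2–O3 bond with release of the catalyst moves O3 onto the former carbene carbon and leaves the C2=C3 bond of the new ring. The closest known reaction type is the 1,2-alkoxy or 1,2-thio shift of carbenes that carry the heteroatom on the neighbouring carbon, known for acyclic dialkoxy carbenes and as the ring enlargement of 2-(diazoalkyl)-1,3-dithiolanes to dihydro-1,4-dithiins; a catechol ketal with aryl ether oxygens has not served as the migrating partner. The 1,4-dioxine ring is closed by three-membered (3-exo) attack of O3 on the carbenoid carbon followed by fragmentation of the internal C2–O3 bond, so the five-membered 1,3-benzodioxole grows by the exocyclic carbon to the six-membered ring. No stereocentre is formed: the racemic ketal stereocentre of 8 is destroyed and the product is an achiral enediol diether, both stereocentres being set in step 8. The step needs oxygen migration in place of aryl migration and migration of O3 in place of O1: the aryl group on C2 is the 3,5-disilyloxyphenyl ring, a poor migrating group without a para donor, while O1 is the weaker and more shielded donor because the ester stands para and the bromine ortho to it. Slow thermal release of 9 keeps its concentration low, which should suppress azine formation and carbene dimerisation.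

Step 8
Reactants: 10 methyl 8-bromo-3-[3,4-bis(TBSO)phenyl]-2-[3,5-bis(TBSO)phenyl]-1,4-benzodioxine-6-carboxylate
Product: 11 methyl (2S,3R)-8-bromo-3-[3,4-bis(TBSO)phenyl]-2-[3,5-bis(TBSO)phenyl]-2,3-dihydro-1,4-benzodioxine-6-carboxylate (cis)
Conditions: (R)-TRIP-derived N-triflyl phosphoramide (10 mol%), Hantzsch ester (diethyl 2,6-dimethyl-1,4-dihydropyridine-3,5-dicarboxylate), toluene, 40 °C
Reagents that add atoms: none
Why: Proposed new method: the strong chiral acid should protonate the enediol diether at C2, because the resulting C3 oxocarbenium ion is stabilised by O4 and the para-silyloxyphenyl ring, and hold it as an ion pair with the chiral anion; proton loss and re-addition interconvert the two enantiomeric cations (dynamic kinetic resolution), the C2 aryl group stands pseudo-axial to avoid allylic strain, and the Hantzsch ester delivers hydride to the opposite face of C3, which fixes the cis relationship, while the chiral anion selects which enantiomeric ion pair is reduced and so sets both stereocentres as 2S,3R (the mirror-image catalyst is taken if the sense of induction proves opposite); the closest known reaction type is the chiral phosphoric acid and Hantzsch ester transfer hydrogenation of 2,3-disubstituted quinolines and 3-aryl-1,4-benzoxazines, which gives cis products by the same dynamic course, together with Hantzsch ester reductions of benzopyrylium ions.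

Step 9
Reactants: 11 methyl (2S,3R)-8-bromo-3-[3,4-bis(TBSO)phenyl]-2-[3,5-bis(TBSO)phenyl]-2,3-dihydro-1,4-benzodioxine-6-carboxylate
Product: 12 methyl (2S,3R)-3-[3,4-bis(TBSO)phenyl]-2-[3,5-bis(TBSO)phenyl]-2,3-dihydro-1,4-benzodioxine-6-carboxylate
Conditions: H2 (1 atm), Pd/C, Et3N, EtOAc, rt
Reagents that add atoms: none
Why: Palladium-catalysed hydrodebromination removes the blocking bromine, while triethylamine takes up HBr and slows hydrogenolysis of the benzylic C–O bonds, so both stereocentres stay untouched.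

Step 10
Reactants: 12 methyl (2S,3R)-3-[3,4-bis(TBSO)phenyl]-2-[3,5-bis(TBSO)phenyl]-2,3-dihydro-1,4-benzodioxine-6-carboxylate
Product: 13 [(2S,3R)-3-[3,4-bis(TBSO)phenyl]-2-[3,5-bis(TBSO)phenyl]-2,3-dihydro-1,4-benzodioxin-6-yl]methanol
Conditions: i-Bu2AlH, CH2Cl2, −78 to 0 °C; aq. potassium sodium tartrate
Reagents that add atoms: none
Why: Hydride reduction of the ester to the primary benzylic alcohol leaves the aryl silyl ethers and the benzodioxane ring intact.

Step 11
Reactants: 13 [(2S,3R)-3-[3,4-bis(TBSO)phenyl]-2-[3,5-bis(TBSO)phenyl]-2,3-dihydro-1,4-benzodioxin-6-yl]methanol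
Product: 14 (2S,3R)-6-(bromomethyl)-3-[3,4-bis(TBSO)phenyl]-2-[3,5-bis(TBSO)phenyl]-2,3-dihydro-1,4-benzodioxine
Conditions: CBr4, PPh3, CH2Cl2, 0 °C
Reagents that add atoms: carbon tetrabromide, BrC(Br)(Br)Br
Why: The Appel reaction converts the benzylic alcohol into the bromide under neutral conditions that cannot ionise the benzylic C–O bonds of the ring.

Step 12
Reactants: 14 (2S,3R)-6-(bromomethyl)-3-[3,4-bis(TBSO)phenyl]-2-[3,5-bis(TBSO)phenyl]-2,3-dihydro-1,4-benzodioxine
Product: 15 diethyl {[(2S,3R)-3-[3,4-bis(TBSO)phenyl]-2-[3,5-bis(TBSO)phenyl]-2,3-dihydro-1,4-benzodioxin-6-yl]methyl}phosphonate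
Conditions: P(OEt)3, neat, 120 °C
Reagents that add atoms: triethyl phosphite, CCOP(OCC)OCC
Why: The Michaelis–Arbuzov reaction of the activated benzylic bromide gives the phosphonate without touching the stereocentres.

Step 13
Reactants: 16 3,5-dihydroxybenzaldehyde
Product: 17 3,5-bis(TBSO)benzaldehyde
Conditions: TBSCl, imidazole, DMF, rt
Reagents that add atoms: tert-butyldimethylsilyl chloride, CC(C)(C)[Si](C)(C)Cl
Why: Silylation of the two phenols as in step 1 gives the aldehyde partner for the olefination.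

Step 14
Reactants: 15 diethyl {[(2S,3R)-3-[3,4-bis(TBSO)phenyl]-2-[3,5-bis(TBSO)phenyl]-2,3-dihydro-1,4-benzodioxin-6-yl]methyl}phosphonate; 17 3,5-bis(TBSO)benzaldehyde
Product: 18 (2S,3R)-3-[3,4-bis(TBSO)phenyl]-2-[3,5-bis(TBSO)phenyl]-6-[(E)-2-[3,5-bis(TBSO)phenyl]ethenyl]-2,3-dihydro-1,4-benzodioxine
Conditions: NaH, THF, 0 °C to rt
Reagents that add atoms: none
Why: Horner–Wadsworth–Emmons olefination of the benzylic phosphonate anion with the aryl aldehyde should give the E-stilbene, and C2 and C3 carry no hydrogen acidic enough to be epimerised.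

Step 15
Reactants: 18 (2S,3R)-3-[3,4-bis(TBSO)phenyl]-2-[3,5-bis(TBSO)phenyl]-6-[(E)-2-[3,5-bis(TBSO)phenyl]ethenyl]-2,3-dihydro-1,4-benzodioxine
Product: 19 5-[(E)-2-[(2S,3R)-3-(3,4-dihydroxyphenyl)-2-(3,5-dihydroxyphenyl)-2,3-dihydro-1,4-benzodioxin-6-yl]ethenyl]benzene-1,3-diol (CNP0283264.2)
Conditions: Bu4NF, AcOH, THF, 0 °C
Reagents that add atoms: none
Why: Fluoride desilylation buffered with acetic acid frees all six phenols without strong base or Lewis acid, which should avoid quinone methide opening of the benzylic aryl ether bond and thus cis-to-trans epimerisation.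

**Compound list**
1 | piceatannol, (E)-4-[2-(3,5-dihydroxyphenyl)ethenyl]benzene-1,2-diol | Oc1cc(O)cc(/C=C/c2ccc(O)c(O)c2)c1 | starting material
2 | (E)-1-[3,4-bis(TBSO)phenyl]-2-[3,5-bis(TBSO)phenyl]ethene | CC(C)(C)[Si](C)(C)Oc1cc(O[Si](C)(C)C(C)(C)C)cc(/C=C/c2ccc(O[Si](C)(C)C(C)(C)C)c(O[Si](C)(C)C(C)(C)C)c2)c1 | intermediate
3 | rac-(1R,2R)-1-[3,4-bis(TBSO)phenyl]-2-[3,5-bis(TBSO)phenyl]ethane-1,2-diol (racemic threo; one enantiomer drawn) | O[C@H](c1ccc(O[Si](C)(C)C(C)(C)C)c(O[Si](C)(C)C(C)(C)C)c1)[C@H](O)c1cc(O[Si](C)(C)C(C)(C)C)cc(O[Si](C)(C)C(C)(C)C)c1 | intermediate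
4 | 1-[3,4-bis(TBSO)phenyl]-2-[3,5-bis(TBSO)phenyl]ethane-1,2-dione | O=C(c1ccc(O[Si](C)(C)C(C)(C)C)c(O[Si](C)(C)C(C)(C)C)c1)C(=O)c1cc(O[Si](C)(C)C(C)(C)C)cc(O[Si](C)(C)C(C)(C)C)c1 | intermediate
5 | 1-[3,4-bis(TBSO)phenyl]-2-[3,5-bis(TBSO)phenyl]-2,2-dimethoxyethan-1-one | COC(OC)(c1cc(O[Si](C)(C)C(C)(C)C)cc(O[Si](C)(C)C(C)(C)C)c1)C(=O)c1ccc(O[Si](C)(C)C(C)(C)C)c(O[Si](C)(C)C(C)(C)C)c1 | intermediate
6 | methyl 3-bromo-4,5-dihydroxybenzoate | COC(=O)c1cc(Br)c(O)c(O)c1 | starting material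
7 | methyl 7-bromo-2-[3,4-bis(TBSO)benzoyl]-2-[3,5-bis(TBSO)phenyl]-1,3-benzodioxole-5-carboxylate (racemic) | COC(=O)c1cc(Br)c2OC(c3cc(O[Si](C)(C)C(C)(C)C)cc(O[Si](C)(C)C(C)(C)C)c3)(C(=O)c3ccc(O[Si](C)(C)C(C)(C)C)c(O[Si](C)(C)C(C)(C)C)c3)Oc2c1 | intermediate
8 | N-tosylhydrazone of ketone 7 (racemic) | COC(=O)c1cc(Br)c2OC(c3cc(O[Si](C)(C)C(C)(C)C)cc(O[Si](C)(C)C(C)(C)C)c3)(C(=NNS(=O)(=O)c3ccc(C)cc3)c3ccc(O[Si](C)(C)C(C)(C)C)c(O[Si](C)(C)C(C)(C)C)c3)Oc2c1 | intermediate
9 | methyl 7-bromo-2-{[3,4-bis(TBSO)phenyl](diazo)methyl}-2-[3,5-bis(TBSO)phenyl]-1,3-benzodioxole-5-carboxylate (racemic, not isolated) | COC(=O)c1cc(Br)c2OC(c3cc(O[Si](C)(C)C(C)(C)C)cc(O[Si](C)(C)C(C)(C)C)c3)(C(=[N+]=[N-])c3ccc(O[Si](C)(C)C(C)(C)C)c(O[Si](C)(C)C(C)(C)C)c3)Oc2c1 | intermediate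
10 | methyl 8-bromo-3-[3,4-bis(TBSO)phenyl]-2-[3,5-bis(TBSO)phenyl]-1,4-benzodioxine-6-carboxylate | COC(=O)c1cc(Br)c2OC(c3cc(O[Si](C)(C)C(C)(C)C)cc(O[Si](C)(C)C(C)(C)C)c3)=C(c3ccc(O[Si](C)(C)C(C)(C)C)c(O[Si](C)(C)C(C)(C)C)c3)Oc2c1 | intermediate
11 | methyl (2S,3R)-8-bromo-3-[3,4-bis(TBSO)phenyl]-2-[3,5-bis(TBSO)phenyl]-2,3-dihydro-1,4-benzodioxine-6-carboxylate | COC(=O)c2cc(Br)c3c(c2)O[C@H](c2ccc(O[Si](C)(C)C(C)(C)C)c(O[Si](C)(C)C(C)(C)C)c2)[C@H](c2cc(O[Si](C)(C)C(C)(C)C)cc(O[Si](C)(C)C(C)(C)C)c2)O3 | intermediate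
12 | methyl (2S,3R)-3-[3,4-bis(TBSO)phenyl]-2-[3,5-bis(TBSO)phenyl]-2,3-dihydro-1,4-benzodioxine-6-carboxylate | COC(=O)c2ccc3c(c2)O[C@H](c2ccc(O[Si](C)(C)C(C)(C)C)c(O[Si](C)(C)C(C)(C)C)c2)[C@H](c2cc(O[Si](C)(C)C(C)(C)C)cc(O[Si](C)(C)C(C)(C)C)c2)O3 | intermediate
13 | [(2S,3R)-3-[3,4-bis(TBSO)phenyl]-2-[3,5-bis(TBSO)phenyl]-2,3-dihydro-1,4-benzodioxin-6-yl]methanol | OCc2ccc3c(c2)O[C@H](c2ccc(O[Si](C)(C)C(C)(C)C)c(O[Si](C)(C)C(C)(C)C)c2)[C@H](c2cc(O[Si](C)(C)C(C)(C)C)cc(O[Si](C)(C)C(C)(C)C)c2)O3 | intermediate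
14 | (2S,3R)-6-(bromomethyl)-3-[3,4-bis(TBSO)phenyl]-2-[3,5-bis(TBSO)phenyl]-2,3-dihydro-1,4-benzodioxine | BrCc2ccc3c(c2)O[C@H](c2ccc(O[Si](C)(C)C(C)(C)C)c(O[Si](C)(C)C(C)(C)C)c2)[C@H](c2cc(O[Si](C)(C)C(C)(C)C)cc(O[Si](C)(C)C(C)(C)C)c2)O3 | intermediate
15 | diethyl {[(2S,3R)-3-[3,4-bis(TBSO)phenyl]-2-[3,5-bis(TBSO)phenyl]-2,3-dihydro-1,4-benzodioxin-6-yl]methyl}phosphonate | CCOP(=O)(OCC)Cc2ccc3c(c2)O[C@H](c2ccc(O[Si](C)(C)C(C)(C)C)c(O[Si](C)(C)C(C)(C)C)c2)[C@H](c2cc(O[Si](C)(C)C(C)(C)C)cc(O[Si](C)(C)C(C)(C)C)c2)O3 | intermediate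
16 | 3,5-dihydroxybenzaldehyde | O=Cc1cc(O)cc(O)c1 | starting material
17 | 3,5-bis(TBSO)benzaldehyde | O=Cc1cc(O[Si](C)(C)C(C)(C)C)cc(O[Si](C)(C)C(C)(C)C)c1 | intermediate
18 | (2S,3R)-3-[3,4-bis(TBSO)phenyl]-2-[3,5-bis(TBSO)phenyl]-6-[(E)-2-[3,5-bis(TBSO)phenyl]ethenyl]-2,3-dihydro-1,4-benzodioxine | CC(C)(C)[Si](C)(C)Oc1cc(O[Si](C)(C)C(C)(C)C)cc(/C=C/c2ccc3c(c2)O[C@H](c2ccc(O[Si](C)(C)C(C)(C)C)c(O[Si](C)(C)C(C)(C)C)c2)[C@H](c2cc(O[Si](C)(C)C(C)(C)C)cc(O[Si](C)(C)C(C)(C)C)c2)O3)c1 | intermediate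
19 | 5-[(E)-2-[(2S,3R)-3-(3,4-dihydroxyphenyl)-2-(3,5-dihydroxyphenyl)-2,3-dihydro-1,4-benzodioxin-6-yl]ethenyl]benzene-1,3-diol | Oc1cc(O)cc(/C=C/c2ccc3c(c2)O[C@H](c2ccc(O)c(O)c2)[C@H](c2cc(O)cc(O)c2)O3)c1 | target

Total step count: 15. Longest linear sequence: 14 steps (steps 1 to 12, then 14 and 15).

**Steps most likely to fail**

Step 7 (proposed new method). Aryl migration, carbene dimerisation or insertion into adventitious water may outrun the oxygen shift, or the wrong ring oxygen may migrate and give the regioisomeric benzodioxine. The fallback uses known chemistry without a change of ring size. It sets out from diol 3: DDQ oxidises selectively the carbinol beside the para-silyloxyphenyl ring to 2-hydroxy-1-[3,4-bis(TBSO)phenyl]-2-[3,5-bis(TBSO)phenyl]ethan-1-one F1. Mitsunobu etherification (PPh3, DIAD) with catechol 6 at its more acidic hydroxyl, the one para to the ester, gives methyl 3-bromo-4-{2-[3,4-bis(TBSO)phenyl]-1-[3,5-bis(TBSO)phenyl]-2-oxoethoxy}-5-hydroxybenzoate F2. TsOH in toluene with azeotropic removal of water closes the hemiketal and dehydrates it, and the route is rejoined at benzodioxine 10.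

Step 8 (proposed new method). Protonation of the enol ether by the chiral acid may be too slow, or the two enantiomeric ion pairs may be discriminated poorly, so that enantioselectivity or the cis preference is lost. The fallback sets out from 10: heterogeneous syn-hydrogenation (H2, Pd/C, Et3N, EtOAc) adds both hydrogens from one face and removes the bromine in the same operation, giving the racemic cis ester F3. Preparative chromatography on a chiral stationary phase separates the enantiomers, and the route is rejoined at 12.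

Step 5. Ionisation of the ketal carbon beside the carbonyl group may be slow, so that ketal exchange with the deactivated, hindered catechol stalls or silyl ethers are lost first. The fallback sets out from diketone 4 and catechol 6 and builds the benzodioxole by carbene chemistry. TsNHNH2 condenses at the more electrophilic carbonyl of 4 to give the monotosylhydrazone F4, and Et3N converts it into 2-diazo-1-[3,4-bis(TBSO)phenyl]-2-[3,5-bis(TBSO)phenyl]ethan-1-one F5. Ag2O oxidises 6 to methyl 3-bromo-4,5-dioxocyclohexa-1,5-diene-1-carboxylate F6. Rh2(OAc)4-catalysed reaction of F5 with F6 (carbonyl ylide, then 1,5-electrocyclisation, the known 1,3-dioxole synthesis from carbenes and 1,2-diones) rejoins the route at ketal 7.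

**Further compounds**
F1 | step 7 | 2-hydroxy-1-[3,4-bis(TBSO)phenyl]-2-[3,5-bis(TBSO)phenyl]ethan-1-one (racemic) | O=C(c1ccc(O[Si](C)(C)C(C)(C)C)c(O[Si](C)(C)C(C)(C)C)c1)C(O)c1cc(O[Si](C)(C)C(C)(C)C)cc(O[Si](C)(C)C(C)(C)C)c1
F2 | step 7 | methyl 3-bromo-4-{2-[3,4-bis(TBSO)phenyl]-1-[3,5-bis(TBSO)phenyl]-2-oxoethoxy}-5-hydroxybenzoate (racemic) | COC(=O)c1cc(Br)c(OC(c2cc(O[Si](C)(C)C(C)(C)C)cc(O[Si](C)(C)C(C)(C)C)c2)C(=O)c2ccc(O[Si](C)(C)C(C)(C)C)c(O[Si](C)(C)C(C)(C)C)c2)c(O)c1
F3 | step 8 | racemic cis ester, 1:1 mixture of 12 and its (2R,3S) enantiomer (the latter drawn) | COC(=O)c2ccc3c(c2)O[C@@H](c2ccc(O[Si](C)(C)C(C)(C)C)c(O[Si](C)(C)C(C)(C)C)c2)[C@@H](c2cc(O[Si](C)(C)C(C)(C)C)cc(O[Si](C)(C)C(C)(C)C)c2)O3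
F4 | step 5 | monotosylhydrazone of 4 at the carbonyl bearing the 3,5-bis(TBSO)phenyl ring | Cc1ccc(cc1)S(=O)(=O)NN=C(c1cc(O[Si](C)(C)C(C)(C)C)cc(O[Si](C)(C)C(C)(C)C)c1)C(=O)c1ccc(O[Si](C)(C)C(C)(C)C)c(O[Si](C)(C)C(C)(C)C)c1
F5 | step 5 | 2-diazo-1-[3,4-bis(TBSO)phenyl]-2-[3,5-bis(TBSO)phenyl]ethan-1-one | [N-]=[N+]=C(c1cc(O[Si](C)(C)C(C)(C)C)cc(O[Si](C)(C)C(C)(C)C)c1)C(=O)c1ccc(O[Si](C)(C)C(C)(C)C)c(O[Si](C)(C)C(C)(C)C)c1
F6 | step 5 | methyl 3-bromo-4,5-dioxocyclohexa-1,5-diene-1-carboxylate | COC(=O)C1=CC(=O)C(=O)C(Br)=C1
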